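**Retrosynthetic overview**
1. 16 ⇒ 15: one BCl3 operation removes both benzyl ethers and the carbonyl-chelated 5-O-methyl; the 7-O-methyl stays.
2. Ring C is the only ring made (rings A and B are bought): cyclodehydration of 2-prenyl-1,3-diketone 14 ⇐ C-prenylation of 13 ⇐ Baker–Venkataraman union of ring A ketone 7 with ring B acid 10.
3. 7 ⇐ ortho-acetylation of the symmetric phenol 6; its single OH, para to the side chain, becomes O1, which fixes the side chain at C6.
4. Key disconnection ArCH2–C(=O)iPr: 6 ⇐ para-quinone methide 5 (benzylic acceptor, from sulfone 3 and aldehyde 1) + isobutyraldehyde 4 used as an acyl anion under carbene catalysis.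

Assumption: the target SMILES has no stereocentre and no stereogenic double bond, so the target is one achiral compound; the only stereocentre on the way (C2 of 14, racemic) becomes sp2 in step 7.
Purchased: 1, 4 and 8 (catalogue compounds) plus common reagents (p-TolSO2Na, AcOH, BnBr, prenyl bromide).

**Step 1**
Reactants: 1 4-hydroxy-2,6-dimethoxybenzaldehyde
Product: 3 3,5-dimethoxy-4-{[(4-methylphenyl)sulfonyl]methyl}phenol, via benzylic alcohol 2 (not isolated)
Conditions: NaBH4 (1.0 equiv), MeOH, 0 °C; then p-TolSO2Na (1.5 equiv), HCO2H/H2O, rt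
Reagents that add atoms: sodium p-toluenesulfinate, Cc1ccc(cc1)S(=O)[O-].[Na+]
Why: Aldehyde reduction followed by SN1 sulfonylation: the electron-rich para-hydroxybenzyl alcohol 2 ionises in dilute formic acid and the cation is trapped at sulfur by the sulfinate, giving a crystalline sulfone that stores the latent quinone methide.

**Step 2**
Reactants: 3 3,5-dimethoxy-4-{[(4-methylphenyl)sulfonyl]methyl}phenol; 4 isobutyraldehyde (2-methylpropanal)
Product: 6 1-(4-hydroxy-2,6-dimethoxyphenyl)-3-methylbutan-2-one, via para-quinone methide 5 (not isolated)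
Conditions: 3-benzyl-5-(2-hydroxyethyl)-4-methylthiazolium chloride (20 mol %), Cs2CO3 (2.5 equiv), 4 (3 equiv), THF, 40 °C; 3 added over 4 h
Reagents that add atoms: none
Why: Proposed new method: Cs2CO3 expels sulfinate from the phenoxide of 3 to give 5, whose exocyclic CH2 is a benzylic electrophile, while the thiazol-2-ylidene turns the carbonyl carbon of 4 into an acyl anion equivalent that adds 1,6 to 5 and then releases the carbene (Stetter-type 1,6-hydroacylation), so two carbons that are both electrophilic in their parent forms are joined; the closest known reactions are carbene-catalysed 1,6-additions of aldehydes to isolable para-quinone methides and acyl anion additions to ortho-quinone methides generated in situ, and slow addition of 3 keeps 5 dilute against oligomerisation and attack by the enolate of 6.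

**Step 3**
Reactants: 6 1-(4-hydroxy-2,6-dimethoxyphenyl)-3-methylbutan-2-one
Product: 7 1-[6-hydroxy-2,4-dimethoxy-3-(3-methyl-2-oxobutyl)phenyl]ethan-1-one
Conditions: AcOH, BF3·OEt2 (3 equiv), 90 °C, 2 h; aq. NaOAc work-up
Reagents that add atoms: acetic acid, CC(=O)O
Why: Friedel–Crafts (Fries-type) C-acetylation ortho to the phenol: the two open ring positions of 6 are equivalent by symmetry and both lie ortho to OH, so a single acetophenone forms with the free OH para to the side chain, as in the standard BF3-mediated acetylation of 3,5-dimethoxyphenol.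

**Step 4**
Reactants: 8 2,4-dihydroxybenzoic acid
Product: 10 2,4-bis(benzyloxy)benzoic acid, via benzyl ester 9 (not isolated)
Conditions: BnBr (3.3 equiv), K2CO3 (3.5 equiv), DMF, 60 °C; then NaOH, MeOH/H2O, 70 °C; HCl work-up
Reagents that add atoms: benzyl bromide, BrCc1ccccc1; sodium hydroxide, [Na+].[OH-]
Why: Williamson O-benzylation of all three acidic OH groups, then saponification of the single ester, gives the ring B acid with phenol protection that survives base and weak acid and is removed together with the 5-O-methyl in step 8.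

**Step 5**
Reactants: 10 2,4-bis(benzyloxy)benzoic acid; 7 1-[6-hydroxy-2,4-dimethoxy-3-(3-methyl-2-oxobutyl)phenyl]ethan-1-one
Product: 13 1-[2,4-bis(benzyloxy)phenyl]-3-[6-hydroxy-2,4-dimethoxy-3-(3-methyl-2-oxobutyl)phenyl]propane-1,3-dione, via acid chloride 11 (not isolated), via aryl ester 12 (not isolated)
Conditions: 10, (COCl)2, DMF (cat.), CH2Cl2, 0 °C to rt, then evaporate; 7, K2CO3 (4 equiv), acetone, reflux, 24 h; AcOH quench
Reagents that add atoms: none
Why: O-aroylation followed in the same pot by Baker–Venkataraman rearrangement: the acetyl enolate of ester 12 attacks the neighbouring ester through a six-membered transition state, whereas the side-chain ketone enolate sits para to the ester oxygen and cannot reach it, so only the desired 1,3-diketone forms.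

**Step 6**
Reactants: 13 1-[2,4-bis(benzyloxy)phenyl]-3-[6-hydroxy-2,4-dimethoxy-3-(3-methyl-2-oxobutyl)phenyl]propane-1,3-dione
Product: 14 1-[2,4-bis(benzyloxy)phenyl]-3-[6-hydroxy-2,4-dimethoxy-3-(3-methyl-2-oxobutyl)phenyl]-2-(3-methylbut-2-en-1-yl)propane-1,3-dione (racemic)
Conditions: prenyl bromide (1.1 equiv), K2CO3 (1.2 equiv), acetone, rt to 45 °C
Reagents that add atoms: prenyl bromide (1-bromo-3-methylbut-2-ene), CC(C)=CCBr
Why: SN2 C-alkylation of a stabilised β-diketone enolate: the doubly activated CH2 of 13 is the softest nucleophile present and far more acidic than the hindered side-chain ketone, so one prenyl group is installed there; the new stereocentre is racemic and is destroyed in step 7.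

**Step 7**
Reactants: 14 1-[2,4-bis(benzyloxy)phenyl]-3-[6-hydroxy-2,4-dimethoxy-3-(3-methyl-2-oxobutyl)phenyl]-2-(3-methylbut-2-en-1-yl)propane-1,3-dione
Product: 15 2-[2,4-bis(benzyloxy)phenyl]-5,7-dimethoxy-6-(3-methyl-2-oxobutyl)-3-(3-methylbut-2-en-1-yl)-4H-chromen-4-one
Conditions: NaOAc, AcOH, 100 °C
Reagents that add atoms: none
Why: Acid-catalysed cyclodehydration (flavone ring closure): the only free phenol of 14, the one para to the side chain, adds to the ring B ketone and the hemiketal loses water (the sole by-product), so the side chain can only end up at C6, while buffered AcOH leaves the prenyl alkene and benzyl ethers intact.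

**Step 8**
Reactants: 15 2-[2,4-bis(benzyloxy)phenyl]-5,7-dimethoxy-6-(3-methyl-2-oxobutyl)-3-(3-methylbut-2-en-1-yl)-4H-chromen-4-one
Product: 16 2-(2,4-dihydroxyphenyl)-5-hydroxy-7-methoxy-6-(3-methyl-2-oxobutyl)-3-(3-methylbut-2-en-1-yl)-4H-chromen-4-one (CNP0291994.0)
Conditions: BCl3 (6 equiv), pentamethylbenzene (6 equiv), CH2Cl2, −78 °C to 0 °C; then MeOH, aq. NaHCO3
Reagents that add atoms: none
Why: Lewis-acid ether cleavage: BCl3 removes the two benzyl groups (pentamethylbenzene traps the benzyl cations by Friedel–Crafts alkylation) and, through the six-membered chelate with the C4 carbonyl, only the 5-O-methyl, while the unchelated 7-O-methyl, the prenyl alkene and the ketone survive at or below 0 °C.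

**Compound list**
1 | 4-hydroxy-2,6-dimethoxybenzaldehyde | O=Cc1c(OC)cc(O)cc1OC | starting material
2 | 4-(hydroxymethyl)-3,5-dimethoxyphenol | OCc1c(OC)cc(O)cc1OC | intermediate
3 | 3,5-dimethoxy-4-{[(4-methylphenyl)sulfonyl]methyl}phenol | Cc1ccc(cc1)S(=O)(=O)Cc1c(OC)cc(O)cc1OC | intermediate
4 | isobutyraldehyde (2-methylpropanal) | CC(C)C=O | starting material
5 | 3,5-dimethoxy-4-methylidenecyclohexa-2,5-dien-1-one (para-quinone methide) | C=C1C(OC)=CC(=O)C=C1OC | intermediate
6 | 1-(4-hydroxy-2,6-dimethoxyphenyl)-3-methylbutan-2-one | CC(C)C(=O)Cc1c(OC)cc(O)cc1OC | intermediate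
7 | 1-[6-hydroxy-2,4-dimethoxy-3-(3-methyl-2-oxobutyl)phenyl]ethan-1-one | CC(=O)c1c(O)cc(OC)c(CC(=O)C(C)C)c1OC | intermediate
8 | 2,4-dihydroxybenzoic acid | O=C(O)c1ccc(O)cc1O | starting material
9 | benzyl 2,4-bis(benzyloxy)benzoate | O=C(OCc1ccccc1)c1ccc(OCc2ccccc2)cc1OCc1ccccc1 | intermediate
10 | 2,4-bis(benzyloxy)benzoic acid | O=C(O)c1ccc(OCc2ccccc2)cc1OCc1ccccc1 | intermediate
11 | 2,4-bis(benzyloxy)benzoyl chloride | O=C(Cl)c1ccc(OCc2ccccc2)cc1OCc1ccccc1 | intermediate
12 | 2-acetyl-3,5-dimethoxy-4-(3-methyl-2-oxobutyl)phenyl 2,4-bis(benzyloxy)benzoate | CC(=O)c1c(OC(=O)c2ccc(OCc3ccccc3)cc2OCc2ccccc2)cc(OC)c(CC(=O)C(C)C)c1OC | intermediate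
13 | 1-[2,4-bis(benzyloxy)phenyl]-3-[6-hydroxy-2,4-dimethoxy-3-(3-methyl-2-oxobutyl)phenyl]propane-1,3-dione | CC(C)C(=O)Cc1c(OC)cc(O)c(C(=O)CC(=O)c2ccc(OCc3ccccc3)cc2OCc2ccccc2)c1OC | intermediate
14 | 1-[2,4-bis(benzyloxy)phenyl]-3-[6-hydroxy-2,4-dimethoxy-3-(3-methyl-2-oxobutyl)phenyl]-2-(3-methylbut-2-en-1-yl)propane-1,3-dione (racemic at C2) | CC(C)C(=O)Cc1c(OC)cc(O)c(C(=O)C(CC=C(C)C)C(=O)c2ccc(OCc3ccccc3)cc2OCc2ccccc2)c1OC | intermediate
15 | 2-[2,4-bis(benzyloxy)phenyl]-5,7-dimethoxy-6-(3-methyl-2-oxobutyl)-3-(3-methylbut-2-en-1-yl)-4H-chromen-4-one | COc1cc2oc(-c3ccc(OCc4ccccc4)cc3OCc3ccccc3)c(CC=C(C)C)c(=O)c2c(OC)c1CC(=O)C(C)C | intermediate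
16 | 2-(2,4-dihydroxyphenyl)-5-hydroxy-7-methoxy-6-(3-methyl-2-oxobutyl)-3-(3-methylbut-2-en-1-yl)-4H-chromen-4-one | COc1cc2oc(-c3ccc(O)cc3O)c(CC=C(C)C)c(=O)c2c(O)c1CC(=O)C(C)C | target

**Totals**
Total steps: 8. Longest linear sequence: 7 (steps 1, 2, 3, 5, 6, 7, 8 from aldehyde 1); step 4 is a one-step side branch.

**Steps most likely to fail, with fallbacks**

Step 2. The unsubstituted quinone methide 5 may oligomerise, alkylate the carbene, or be attacked by the enolate of 6 before the acyl anion arrives. The fallback sets out from aldehyde 1 and comes back to the route at 6, replacing steps 1 and 2. It changes both partners: a nitronate serves as the acyl anion equivalent and the aldehyde carbon of 1 is the acceptor. Henry condensation of 1 with 2-methyl-1-nitropropane (NH4OAc, AcOH, 100 °C) gives the nitroalkene 3,5-dimethoxy-4-[(1E)-3-methyl-2-nitrobut-1-en-1-yl]phenol F1. Fe powder in AcOH/H2O at 80 °C then reduces F1 to the enamine/oxime stage and hydrolyses it (reductive Nef reaction) to ketone 6.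

Step 6. Risks are O-alkylation of the diketone enolate or of the ring A phenoxide, and attack of acid on the prenyl alkene during the ring closure that follows. The fallback sets out from diketone 13 and comes back at 15. Alkylation with allyl bromide (K2CO3, acetone) gives 1-[2,4-bis(benzyloxy)phenyl]-3-[6-hydroxy-2,4-dimethoxy-3-(3-methyl-2-oxobutyl)phenyl]-2-(prop-2-en-1-yl)propane-1,3-dione F2. Ring C is then closed under stronger acid that an allyl group tolerates (TsOH, toluene, 110 °C) to 2-[2,4-bis(benzyloxy)phenyl]-5,7-dimethoxy-6-(3-methyl-2-oxobutyl)-3-(prop-2-en-1-yl)-4H-chromen-4-one F3. Olefin cross-metathesis of F3 with 2-methylbut-2-ene (second-generation Grubbs catalyst, RuCl2(=CHPh)(PCy3)(H2IMes), CH2Cl2, 40 °C) turns allyl into prenyl and gives 15.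

Step 8. BCl3 and the HCl it releases may add to the prenyl alkene, or dehydrate the freed 5-OH onto the side-chain ketone to a benzofuran. The fallback sets out from 15 and comes back at 16, splitting the unmasking into two orthogonal reactions. MgI2·OEt2 (THF, 60 °C) cleaves only the carbonyl-chelated 5-O-methyl and gives 2-[2,4-bis(benzyloxy)phenyl]-5-hydroxy-7-methoxy-6-(3-methyl-2-oxobutyl)-3-(3-methylbut-2-en-1-yl)-4H-chromen-4-one F4. Catalytic transfer hydrogenolysis (Pd/C, 1,4-cyclohexadiene, EtOH, rt) then removes the two benzyl groups faster than it touches the trisubstituted alkene and gives 16.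

**Further compounds**
F1 | step 2 | 3,5-dimethoxy-4-[(1E)-3-methyl-2-nitrobut-1-en-1-yl]phenol | CC(C)/C(=C\c1c(OC)cc(O)cc1OC)[N+](=O)[O-]
F2 | step 6 | 1-[2,4-bis(benzyloxy)phenyl]-3-[6-hydroxy-2,4-dimethoxy-3-(3-methyl-2-oxobutyl)phenyl]-2-(prop-2-en-1-yl)propane-1,3-dione (racemic at C2) | CC(C)C(=O)Cc1c(OC)cc(O)c(C(=O)C(CC=C)C(=O)c2ccc(OCc3ccccc3)cc2OCc2ccccc2)c1OC
F3 | step 6 | 2-[2,4-bis(benzyloxy)phenyl]-5,7-dimethoxy-6-(3-methyl-2-oxobutyl)-3-(prop-2-en-1-yl)-4H-chromen-4-one | COc1cc2oc(-c3ccc(OCc4ccccc4)cc3OCc3ccccc3)c(CC=C)c(=O)c2c(OC)c1CC(=O)C(C)C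
F4 | step 8 | 2-[2,4-bis(benzyloxy)phenyl]-5-hydroxy-7-methoxy-6-(3-methyl-2-oxobutyl)-3-(3-methylbut-2-en-1-yl)-4H-chromen-4-one | COc1cc2oc(-c3ccc(OCc4ccccc4)cc3OCc3ccccc3)c(CC=C(C)C)c(=O)c2c(O)c1CC(=O)C(C)C
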